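The ten-membered carbocycle (ring atoms C1–C10: C1 bears the exocyclic methylene, C4 the secondary methyl, C5 the quaternary centre, C7=C8 is Z, C10 bears CO2Me) is disconnected at its trisubstituted C9=C10 alkene. That bond belongs to an α-alkenyl acrylate whose ester lies trans to C8, which is what a phosphonoacetate olefination delivers. One intramolecular Horner–Wadsworth–Emmons reaction therefore closes the ring and completes the cross-conjugated triene. Its precursor is an open chain with a (Z)-enal at C9 and a dimethyl α-phosphono ester at C10 attached to the C1 methylene carbon. C4/C5 come from one enantioselective Diels–Alder reaction, the side-chain carbinol C12 from a CBS reduction.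

Key step: step 20

Remarks on the chemistry.
- Numbering: the side chain on C5 is C11 (CH2) and C12 (carbinol carbon).
- Assumption: (R)-2-methylbutanoic acid, methyl bis(2,2,2-trifluoroethyl)phosphonoacetate and both antipodes of the two oxazaborolidines are purchased.
- The two ends of the cleaved six-membered ring are told apart by the silyloxy group placed in the cycloaddition (C7 aldehyde, C2 acid).
- The furan is in place before the ring cleavage, so OsO4/NaIO4 is used and ozone is avoided.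
- C9 is carried as a silyl-protected Z allylic alcohol and oxidised last, so no Z enal derivative meets acid.
- The 1,1-disubstituted alkene at C1 comes from a cross-coupling, so no deprotonation has to choose between a methyl group and the C2 methylene.

Step 1
Reactants: 1 but-3-en-2-one
Product: 2 2-[tri(propan-2-yl)silyloxy]buta-1,3-diene
Conditions: i-Pr3SiOTf, Et3N, Et2O, 0 °C to rt
Reagents that add atoms: tri(propan-2-yl)silyl trifluoromethanesulfonate, CC(C)[Si](OS(=O)(=O)C(F)(F)F)(C(C)C)C(C)C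
Why: O-Silylation of the enolised methyl ketone (silyl enol ether formation) gives the 2-silyloxydiene; the bulky silyl group is chosen because the enol ether has to survive six further steps.

Step 2
Reactants: 3 (E)-2-methylbut-2-enal; 2 2-[tri(propan-2-yl)silyloxy]buta-1,3-diene
Product: 4 (1R,6R)-1,6-dimethyl-4-[tri(propan-2-yl)silyloxy]cyclohex-3-ene-1-carbaldehyde
Conditions: (S)-o-tolyl-CBS-oxazaborolidine (20 mol %), Tf2NH (20 mol %), CH2Cl2, −78 to −40 °C
Reagents that add atoms: none
Why: Catalytic enantioselective Diels–Alder reaction of the enal held as its oxazaborolidinium complex: the nucleophilic diene terminus bonds to C4 ("para" adduct, silyloxy on C2), suprafacial addition to the E enal fixes the cis C4-Me/C5-Me relation, and the catalyst must shield the Cα-Si face so that the diene adds to Cα-Re (the S catalyst is proposed from the formyl C–H···O binding model, the sense is to be confirmed on 4, and the equally available antipode is the remedy if it is opposite).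

Step 3
Reactants: 4 (1R,6R)-1,6-dimethyl-4-[tri(propan-2-yl)silyloxy]cyclohex-3-ene-1-carbaldehyde
Product: 5 {(1R,6R)-1,6-dimethyl-4-[tri(propan-2-yl)silyloxy]cyclohex-3-en-1-yl}methanol
Conditions: NaBH4, MeOH, 0 °C
Reagents that add atoms: none
Why: Borohydride reduction of the hindered, non-enolisable aldehyde; the silyl enol ether is inert and no stereocentre is touched.

Step 4
Reactants: 5 {(1R,6R)-1,6-dimethyl-4-[tri(propan-2-yl)silyloxy]cyclohex-3-en-1-yl}methanol
Product: 7 {[(4R,5R)-4-(iodomethyl)-4,5-dimethylcyclohex-1-en-1-yl]oxy}tri(propan-2-yl)silane, via neopentyl triflate 6 (not isolated)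
Conditions: Tf2O, 2,6-lutidine, CH2Cl2, −78 °C; then n-Bu4NI, DMF, rt to 40 °C
Reagents that add atoms: tetrabutylammonium iodide, CCCC[N+](CCCC)(CCCC)CCCC.[I-]; trifluoromethanesulfonic anhydride (triflyl group, in 6 only), O=S(=O)(OS(=O)(=O)C(F)(F)F)C(F)(F)F
Why: Triflation followed by SN2 displacement with iodide (Finkelstein-type); the triflate is a good enough leaving group for substitution at the neopentyl C11 without ionisation, and the buffered, cold conditions spare the silyl enol ether.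

Step 5
Reactants: 8 furan-3-carboxylic acid
Product: 10 N-methoxy-N-methylfuran-3-carboxamide, via acyl imidazole 9 (not isolated)
Conditions: 1,1'-carbonyldiimidazole, CH2Cl2, rt; then MeNHOMe·HCl, rt
Reagents that add atoms: N,O-dimethylhydroxylamine hydrochloride, CNOC.Cl; 1,1'-carbonyldiimidazole (imidazolyl group, in 9 only), O=C(n1ccnc1)n1ccnc1
Why: Weinreb amide synthesis by acyl transfer from the acyl imidazole to the hydroxylamine.

Step 6
Reactants: 7 {[(4R,5R)-4-(iodomethyl)-4,5-dimethylcyclohex-1-en-1-yl]oxy}tri(propan-2-yl)silane; 10 N-methoxy-N-methylfuran-3-carboxamide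
Product: 12 2-{(1S,6R)-1,6-dimethyl-4-[tri(propan-2-yl)silyloxy]cyclohex-3-en-1-yl}-1-(furan-3-yl)ethan-1-one, via neopentyllithium 11 (not isolated)
Conditions: t-BuLi (2.1 equiv), Et2O/pentane, −78 °C; then 10, −78 to 0 °C; aq. NH4Cl
Reagents that add atoms: tert-butyllithium (lithium, in 11 only), [Li]C(C)(C)C
Why: Iodine–lithium exchange, then acylation of the organolithium by the Weinreb amide, whose chelated tetrahedral adduct stops over-addition and whose carbonyl addition at −78 °C should outpace metallation of the furan; C11–C12 is formed without touching C4 or C5 (the change of the C5 descriptor is formal).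

Step 7
Reactants: 12 2-{(1S,6R)-1,6-dimethyl-4-[tri(propan-2-yl)silyloxy]cyclohex-3-en-1-yl}-1-(furan-3-yl)ethan-1-one
Product: 13 (1R)-2-{(1S,6R)-1,6-dimethyl-4-[tri(propan-2-yl)silyloxy]cyclohex-3-en-1-yl}-1-(furan-3-yl)ethan-1-ol
Conditions: (S)-2-methyl-CBS-oxazaborolidine (0.5 equiv), catecholborane, toluene, −78 °C
Reagents that add atoms: none
Why: Corey–Bakshi–Shibata reduction under reagent control: with the planar furyl group as the large substituent and the CH2 arm as the small one, the S catalyst should deliver hydride to the Si face of C12 and give the R carbinol, as with aryl alkyl ketones, while catecholborane leaves the enol ether alone.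

Step 8
Reactants: 13 (1R)-2-{(1S,6R)-1,6-dimethyl-4-[tri(propan-2-yl)silyloxy]cyclohex-3-en-1-yl}-1-(furan-3-yl)ethan-1-ol
Product: 14 tert-butyl[(1R)-2-{(1S,6R)-1,6-dimethyl-4-[tri(propan-2-yl)silyloxy]cyclohex-3-en-1-yl}-1-(furan-3-yl)ethoxy]dimethylsilane
Conditions: t-BuMe2SiOTf, 2,6-lutidine, CH2Cl2, −78 °C
Reagents that add atoms: tert-butyldimethylsilyl trifluoromethanesulfonate, CC(C)(C)[Si](C)(C)OS(=O)(=O)C(F)(F)F
Why: Silylation of the hindered secondary alcohol; the ether prevents lactol formation with the coming C7 aldehyde and oxa-Michael addition to the later enoate and enal.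

Step 9
Reactants: 14 tert-butyl[(1R)-2-{(1S,6R)-1,6-dimethyl-4-[tri(propan-2-yl)silyloxy]cyclohex-3-en-1-yl}-1-(furan-3-yl)ethoxy]dimethylsilane
Product: 16 (3R,4R)-4-[(2R)-2-(tert-butyldimethylsilyloxy)-2-(furan-3-yl)ethyl]-3,4-dimethyl-6-oxohexanoic acid, via α-hydroxy ketone 15 (not isolated)
Conditions: OsO4 (2 mol %), N-methylmorpholine N-oxide, acetone/H2O, 0 °C; then NaIO4, THF/H2O, rt
Reagents that add atoms: 4-methylmorpholine 4-oxide (oxygen, delivered through OsO4), C[N+]1([O-])CCOCC1; water, O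
Why: Dihydroxylation of the electron-rich silyl enol ether (Rubottom-type α-hydroxylation, much faster than attack on the furan) and periodate cleavage of the α-hydroxy ketone (Malaprade-type) open the ring regiospecifically to the C7 aldehyde and the C2 acid.

Step 10
Reactants: 16 (3R,4R)-4-[(2R)-2-(tert-butyldimethylsilyloxy)-2-(furan-3-yl)ethyl]-3,4-dimethyl-6-oxohexanoic acid
Product: 17 (3R,4S,6Z)-4-[(2R)-2-(tert-butyldimethylsilyloxy)-2-(furan-3-yl)ethyl]-8-methoxy-3,4-dimethyl-8-oxooct-6-enoic acid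
Conditions: (CF3CH2O)2P(O)CH2CO2Me (2.2 equiv), KN(SiMe3)2 (2.1 equiv), 18-crown-6, THF, −78 °C; then 16; aq. HCl to pH 3, 0 °C
Reagents that add atoms: methyl 2-[bis(2,2,2-trifluoroethoxy)phosphoryl]acetate, COC(=O)CP(=O)(OCC(F)(F)F)OCC(F)(F)F
Why: Still–Gennari olefination: the electron-poor phosphonate with a dissociated potassium counter-ion eliminates under kinetic control to the Z enoate, while one equivalent of the anion turns the acid into a spectator carboxylate.

Step 11
Reactants: 17 (3R,4S,6Z)-4-[(2R)-2-(tert-butyldimethylsilyloxy)-2-(furan-3-yl)ethyl]-8-methoxy-3,4-dimethyl-8-oxooct-6-enoic acid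
Product: 18 methyl (2Z,5S,6R)-5-[(2R)-2-(tert-butyldimethylsilyloxy)-2-(furan-3-yl)ethyl]-8-hydroxy-5,6-dimethyloct-2-enoate
Conditions: BH3·THF (1.5 equiv), THF, 0 °C; MeOH quench
Reagents that add atoms: none
Why: Chemoselective borane reduction of the carboxylic acid through its acyloxyborane, which is faster than reaction with the conjugated ester, the electron-poor alkene or the furan.

Step 12
Reactants: 18 methyl (2Z,5S,6R)-5-[(2R)-2-(tert-butyldimethylsilyloxy)-2-(furan-3-yl)ethyl]-8-hydroxy-5,6-dimethyloct-2-enoate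
Product: 19 methyl (2Z,5S,6R)-5-[(2R)-2-(tert-butyldimethylsilyloxy)-2-(furan-3-yl)ethyl]-8-iodo-5,6-dimethyloct-2-enoate
Conditions: I2, PPh3, imidazole, CH2Cl2, 0 °C, dark
Reagents that add atoms: iodine, II
Why: Appel-type iodination of the unhindered primary alcohol via the alkoxyphosphonium iodide (SN2); iodine is bound as its phosphine adduct, which protects the furan and the Z enoate.

Step 13
Reactants: 19 methyl (2Z,5S,6R)-5-[(2R)-2-(tert-butyldimethylsilyloxy)-2-(furan-3-yl)ethyl]-8-iodo-5,6-dimethyloct-2-enoate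
Product: 20 (2Z,5S,6R)-5-[(2R)-2-(tert-butyldimethylsilyloxy)-2-(furan-3-yl)ethyl]-8-iodo-5,6-dimethyloct-2-en-1-ol
Conditions: i-Bu2AlH (2.5 equiv), CH2Cl2, −78 °C; aq. KNaC4H4O6 (tartrate)
Reagents that add atoms: none
Why: 1,2-Reduction of the enoate to the allylic alcohol with retention of the Z geometry; the primary iodide and the silyl ether are inert at −78 °C.

Step 14
Reactants: 20 (2Z,5S,6R)-5-[(2R)-2-(tert-butyldimethylsilyloxy)-2-(furan-3-yl)ethyl]-8-iodo-5,6-dimethyloct-2-en-1-ol
Product: 21 (2Z,5S,6R)-5-[(2R)-2-(tert-butyldimethylsilyloxy)-2-(furan-3-yl)ethyl]-8-iodo-5,6-dimethyl-1-(triethylsilyloxy)oct-2-ene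
Conditions: Et3SiCl, imidazole, CH2Cl2, 0 °C
Reagents that add atoms: chlorotriethylsilane, CC[Si](Cl)(CC)CC
Why: Silylation of the primary allylic alcohol with a group that can later be removed beside the secondary tert-butyldimethylsilyl ether.

Step 15
Reactants: 22 2,3-dibromoprop-1-ene; 23 trimethyl phosphite
Product: 24 dimethyl (2-bromoprop-2-en-1-yl)phosphonate
Conditions: neat, 110 °C, MeBr distilled off
Reagents that add atoms: none
Why: Michaelis–Arbuzov reaction at the allylic bromide; the vinylic bromide is inert, and SN2 and SN2' attack lead to the same product.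

Step 16
Reactants: 21 (2Z,5S,6R)-5-[(2R)-2-(tert-butyldimethylsilyloxy)-2-(furan-3-yl)ethyl]-8-iodo-5,6-dimethyl-1-(triethylsilyloxy)oct-2-ene; 24 dimethyl (2-bromoprop-2-en-1-yl)phosphonate
Product: 26 dimethyl {(5R,6S,8Z)-6-[(2R)-2-(tert-butyldimethylsilyloxy)-2-(furan-3-yl)ethyl]-5,6-dimethyl-2-methylidene-10-(triethylsilyloxy)dec-8-en-1-yl}phosphonate, via alkylzinc iodide 25 (not isolated)
Conditions: Zn dust (activated), LiCl, THF, 40 °C; then 24, Pd(OAc)2 (3 mol %), SPhos (6 mol %), THF, rt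
Reagents that add atoms: zinc (in 25 only), [Zn]
Why: LiCl-promoted zinc insertion into the primary iodide and Negishi coupling with the 2-bromoalkene join C2 to C1 and place the exocyclic alkene unambiguously; the base-free conditions avoid dehydrobromination of 24 and tolerate the silyl ethers, the furan and the phosphonate.

Step 17
Reactants: 26 dimethyl {(5R,6S,8Z)-6-[(2R)-2-(tert-butyldimethylsilyloxy)-2-(furan-3-yl)ethyl]-5,6-dimethyl-2-methylidene-10-(triethylsilyloxy)dec-8-en-1-yl}phosphonate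
Product: 28 methyl (6R,7S,9Z)-7-[(2R)-2-(tert-butyldimethylsilyloxy)-2-(furan-3-yl)ethyl]-2-(dimethoxyphosphoryl)-6,7-dimethyl-3-methylidene-11-(triethylsilyloxy)undec-9-enoate (both C2 epimers), via lithiated allylphosphonate 27 (not isolated)
Conditions: LiN(i-Pr)2 (2.2 equiv, commercial solution), THF, −78 °C; ClCO2Me (1.05 equiv), −78 °C; AcOH, −78 °C
Reagents that add atoms: methyl chloroformate, COC(=O)Cl; lithium diisopropylamide (lithium, in 27 only), [Li]N(C(C)C)C(C)C
Why: C-Acylation of a phosphonate-stabilised carbanion by a chloroformate, the usual route to phosphonoacetates (two equivalents of base because the product is more acidic): the hard electrophile should take the α-carbon of the allyl anion, and cold kinetic protonation of the doubly stabilised anion at C10 keeps the alkene exocyclic; the C10 configuration is irrelevant.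

Step 18
Reactants: 28 methyl (6R,7S,9Z)-7-[(2R)-2-(tert-butyldimethylsilyloxy)-2-(furan-3-yl)ethyl]-2-(dimethoxyphosphoryl)-6,7-dimethyl-3-methylidene-11-(triethylsilyloxy)undec-9-enoate
Product: 29 methyl (6R,7S,9Z)-7-[(2R)-2-(tert-butyldimethylsilyloxy)-2-(furan-3-yl)ethyl]-2-(dimethoxyphosphoryl)-11-hydroxy-6,7-dimethyl-3-methylideneundec-9-enoate
Conditions: pyridinium p-toluenesulfonate (0.1 equiv), MeOH/CH2Cl2, 0 °C
Reagents that add atoms: none
Why: Acid-catalysed methanolysis of the primary triethylsilyl ether, far faster than loss of the hindered secondary silyl ether and too mild to move the β,γ-double bond.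

Step 19
Reactants: 29 methyl (6R,7S,9Z)-7-[(2R)-2-(tert-butyldimethylsilyloxy)-2-(furan-3-yl)ethyl]-2-(dimethoxyphosphoryl)-11-hydroxy-6,7-dimethyl-3-methylideneundec-9-enoate
Product: 30 methyl (6R,7S,9Z)-7-[(2R)-2-(tert-butyldimethylsilyloxy)-2-(furan-3-yl)ethyl]-2-(dimethoxyphosphoryl)-6,7-dimethyl-3-methylidene-11-oxoundec-9-enoate
Conditions: Dess–Martin periodinane, NaHCO3, CH2Cl2, 0 °C; short buffered silica plug; used at once
Reagents that add atoms: none
Why: Buffered hypervalent-iodine oxidation of the Z allylic alcohol should give the Z enal without any acid or base able to isomerise it.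

Step 20
Reactants: 30 methyl (6R,7S,9Z)-7-[(2R)-2-(tert-butyldimethylsilyloxy)-2-(furan-3-yl)ethyl]-2-(dimethoxyphosphoryl)-6,7-dimethyl-3-methylidene-11-oxoundec-9-enoate
Product: 31 methyl (1E,3Z,6S,7R)-6-[(2R)-2-(tert-butyldimethylsilyloxy)-2-(furan-3-yl)ethyl]-6,7-dimethyl-10-methylidenecyclodeca-1,3-diene-1-carboxylate
Conditions: LiCl (10 equiv), i-Pr2NEt (5 equiv), MeCN, 25 °C, syringe-pump addition of 30 over 12 h, final concentration about 1 mM
Reagents that add atoms: none
Why: Intramolecular Horner–Wadsworth–Emmons olefination under LiCl/amine (Masamune–Roush) conditions: lithium chelation makes the C10 methine acidic enough for i-Pr2NEt, the anion adds through its α-carbon to the C9 aldehyde, and the β-oxido phosphonate collapses via the oxaphosphetane to the C9=C10 alkene and lithium dimethyl phosphate, an irreversible step that drives the closure. The closest known reaction type is the high-dilution HWE macrocyclisation of ω-formyl phosphonoacetates, used here at the medium-ring limit; the ten-membered carbocycle (C1–C10) is closed by a 10-exo-trig addition to the aldehyde followed by syn elimination. No stereocentre is formed, and both C10 epimers of 30 give the same anion. Three selectivities are needed: α- over γ-attack of the allylic anion (adducts through the methylene terminus cannot eliminate and revert by retro-aldol); ester trans to C8 (the normal preference of α-branched phosphonoacetates, reinforced because it gives the less strained cis,cis-1,3-diene, although a ten-membered ring does not by itself exclude a trans ring alkene); and retention of the Z C7=C8 bond and of the exocyclic alkene (hindered, non-nucleophilic weak base and a low stationary anion concentration). Cyclisation over oligomerisation rests on the slow addition to about 1 mM and on the few rotors between the ends, since the Z alkene and the sp2 centres C1 and C10 are already in place.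

Step 21
Reactants: 31 methyl (1E,3Z,6S,7R)-6-[(2R)-2-(tert-butyldimethylsilyloxy)-2-(furan-3-yl)ethyl]-6,7-dimethyl-10-methylidenecyclodeca-1,3-diene-1-carboxylate
Product: 32 methyl (1E,3Z,6S,7R)-6-[(2R)-2-(furan-3-yl)-2-hydroxyethyl]-6,7-dimethyl-10-methylidenecyclodeca-1,3-diene-1-carboxylate
Conditions: HF·pyridine, pyridine, THF, 0 °C to rt
Reagents that add atoms: none
Why: Fluoride-mediated desilylation under buffered, non-basic conditions, chosen so that no C12 alkoxide arises that could add across the ring to C7 of the dienoate.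

Step 22
Reactants: 32 methyl (1E,3Z,6S,7R)-6-[(2R)-2-(furan-3-yl)-2-hydroxyethyl]-6,7-dimethyl-10-methylidenecyclodeca-1,3-diene-1-carboxylate; 33 (2R)-2-methylbutanoic acid
Product: 34 methyl (1E,3Z,6S,7R)-6-{(2R)-2-(furan-3-yl)-2-[(2R)-2-methylbutanoyloxy]ethyl}-6,7-dimethyl-10-methylidenecyclodeca-1,3-diene-1-carboxylate (CNP0305973.1)
Conditions: N,N'-dicyclohexylcarbodiimide, 4-(dimethylamino)pyridine (0.1 equiv), CH2Cl2, 0 °C to rt
Reagents that add atoms: none
Why: Steglich esterification with retention at C12 (its C–O bond is not broken); low temperature and catalytic DMAP should keep the α-stereocentre of the acid intact.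

Compound list
1 | but-3-en-2-one | CC(=O)C=C | starting material
2 | 2-[tri(propan-2-yl)silyloxy]buta-1,3-diene | C=CC(=C)O[Si](C(C)C)(C(C)C)C(C)C | intermediate
3 | (E)-2-methylbut-2-enal | C/C=C(\C)C=O | starting material
4 | (1R,6R)-1,6-dimethyl-4-[tri(propan-2-yl)silyloxy]cyclohex-3-ene-1-carbaldehyde | C1[C@@H](C)[C@](C)(C=O)CC=C1O[Si](C(C)C)(C(C)C)C(C)C | intermediate
5 | {(1R,6R)-1,6-dimethyl-4-[tri(propan-2-yl)silyloxy]cyclohex-3-en-1-yl}methanol | C1[C@@H](C)[C@](C)(CO)CC=C1O[Si](C(C)C)(C(C)C)C(C)C | intermediate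
6 | {(1R,6R)-1,6-dimethyl-4-[tri(propan-2-yl)silyloxy]cyclohex-3-en-1-yl}methyl trifluoromethanesulfonate | C1[C@@H](C)[C@](C)(COS(=O)(=O)C(F)(F)F)CC=C1O[Si](C(C)C)(C(C)C)C(C)C | intermediate
7 | {[(4R,5R)-4-(iodomethyl)-4,5-dimethylcyclohex-1-en-1-yl]oxy}tri(propan-2-yl)silane | C1[C@@H](C)[C@](C)(CI)CC=C1O[Si](C(C)C)(C(C)C)C(C)C | intermediate
8 | furan-3-carboxylic acid | OC(=O)c1ccoc1 | starting material
9 | (furan-3-yl)(1H-imidazol-1-yl)methanone | O=C(c1ccoc1)n1ccnc1 | intermediate
10 | N-methoxy-N-methylfuran-3-carboxamide | CON(C)C(=O)c1ccoc1 | intermediate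
11 | organolithium from 7 (CH2Li in place of CH2I, ring configuration unchanged) | C1[C@@H](C)[C@](C)(C[Li])CC=C1O[Si](C(C)C)(C(C)C)C(C)C | intermediate
12 | 2-{(1S,6R)-1,6-dimethyl-4-[tri(propan-2-yl)silyloxy]cyclohex-3-en-1-yl}-1-(furan-3-yl)ethan-1-one | C1[C@@H](C)[C@](C)(CC(=O)c2ccoc2)CC=C1O[Si](C(C)C)(C(C)C)C(C)C | intermediate
13 | (1R)-2-{(1S,6R)-1,6-dimethyl-4-[tri(propan-2-yl)silyloxy]cyclohex-3-en-1-yl}-1-(furan-3-yl)ethan-1-ol | C1[C@@H](C)[C@](C)(C[C@@H](O)c2ccoc2)CC=C1O[Si](C(C)C)(C(C)C)C(C)C | intermediate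
14 | tert-butyl[(1R)-2-{(1S,6R)-1,6-dimethyl-4-[tri(propan-2-yl)silyloxy]cyclohex-3-en-1-yl}-1-(furan-3-yl)ethoxy]dimethylsilane | C1[C@@H](C)[C@](C)(C[C@@H](O[Si](C)(C)C(C)(C)C)c2ccoc2)CC=C1O[Si](C(C)C)(C(C)C)C(C)C | intermediate
15 | 4-[(2R)-2-(tert-butyldimethylsilyloxy)-2-(furan-3-yl)ethyl]-2-hydroxy-4,5-dimethylcyclohexan-1-one (C4, C5 as in 14; both C2 epimers) | C1[C@@H](C)[C@](C)(C[C@@H](O[Si](C)(C)C(C)(C)C)c2ccoc2)CC(O)C1=O | intermediate
16 | (3R,4R)-4-[(2R)-2-(tert-butyldimethylsilyloxy)-2-(furan-3-yl)ethyl]-3,4-dimethyl-6-oxohexanoic acid | OC(=O)C[C@@H](C)[C@](C)(C[C@@H](O[Si](C)(C)C(C)(C)C)c1ccoc1)CC=O | intermediate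
17 | (3R,4S,6Z)-4-[(2R)-2-(tert-butyldimethylsilyloxy)-2-(furan-3-yl)ethyl]-8-methoxy-3,4-dimethyl-8-oxooct-6-enoic acid | OC(=O)C[C@@H](C)[C@](C)(C[C@@H](O[Si](C)(C)C(C)(C)C)c1ccoc1)C/C=C\C(=O)OC | intermediate
18 | methyl (2Z,5S,6R)-5-[(2R)-2-(tert-butyldimethylsilyloxy)-2-(furan-3-yl)ethyl]-8-hydroxy-5,6-dimethyloct-2-enoate | OCC[C@@H](C)[C@](C)(C[C@@H](O[Si](C)(C)C(C)(C)C)c1ccoc1)C/C=C\C(=O)OC | intermediate
19 | methyl (2Z,5S,6R)-5-[(2R)-2-(tert-butyldimethylsilyloxy)-2-(furan-3-yl)ethyl]-8-iodo-5,6-dimethyloct-2-enoate | ICC[C@@H](C)[C@](C)(C[C@@H](O[Si](C)(C)C(C)(C)C)c1ccoc1)C/C=C\C(=O)OC | intermediate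
20 | (2Z,5S,6R)-5-[(2R)-2-(tert-butyldimethylsilyloxy)-2-(furan-3-yl)ethyl]-8-iodo-5,6-dimethyloct-2-en-1-ol | ICC[C@@H](C)[C@](C)(C[C@@H](O[Si](C)(C)C(C)(C)C)c1ccoc1)C/C=C\CO | intermediate
21 | (2Z,5S,6R)-5-[(2R)-2-(tert-butyldimethylsilyloxy)-2-(furan-3-yl)ethyl]-8-iodo-5,6-dimethyl-1-(triethylsilyloxy)oct-2-ene | ICC[C@@H](C)[C@](C)(C[C@@H](O[Si](C)(C)C(C)(C)C)c1ccoc1)C/C=C\CO[Si](CC)(CC)CC | intermediate
22 | 2,3-dibromoprop-1-ene | C=C(Br)CBr | starting material
23 | trimethyl phosphite | COP(OC)OC | starting material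
24 | dimethyl (2-bromoprop-2-en-1-yl)phosphonate | C=C(Br)CP(=O)(OC)OC | intermediate
25 | {(3R,4S,6Z)-4-[(2R)-2-(tert-butyldimethylsilyloxy)-2-(furan-3-yl)ethyl]-3,4-dimethyl-8-(triethylsilyloxy)oct-6-en-1-yl}zinc iodide | I[Zn]CC[C@@H](C)[C@](C)(C[C@@H](O[Si](C)(C)C(C)(C)C)c1ccoc1)C/C=C\CO[Si](CC)(CC)CC | intermediate
26 | dimethyl {(5R,6S,8Z)-6-[(2R)-2-(tert-butyldimethylsilyloxy)-2-(furan-3-yl)ethyl]-5,6-dimethyl-2-methylidene-10-(triethylsilyloxy)dec-8-en-1-yl}phosphonate | C=C(CC[C@@H](C)[C@](C)(C[C@@H](O[Si](C)(C)C(C)(C)C)c1ccoc1)C/C=C\CO[Si](CC)(CC)CC)CP(=O)(OC)OC | intermediate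
27 | lithium salt of 26, deprotonated at the CH2P carbon | [Li+].C=C(CC[C@@H](C)[C@](C)(C[C@@H](O[Si](C)(C)C(C)(C)C)c1ccoc1)C/C=C\CO[Si](CC)(CC)CC)[CH-]P(=O)(OC)OC | intermediate
28 | methyl (6R,7S,9Z)-7-[(2R)-2-(tert-butyldimethylsilyloxy)-2-(furan-3-yl)ethyl]-2-(dimethoxyphosphoryl)-6,7-dimethyl-3-methylidene-11-(triethylsilyloxy)undec-9-enoate (C2 epimers) | C=C(CC[C@@H](C)[C@](C)(C[C@@H](O[Si](C)(C)C(C)(C)C)c1ccoc1)C/C=C\CO[Si](CC)(CC)CC)C(P(=O)(OC)OC)C(=O)OC | intermediate
29 | methyl (6R,7S,9Z)-7-[(2R)-2-(tert-butyldimethylsilyloxy)-2-(furan-3-yl)ethyl]-2-(dimethoxyphosphoryl)-11-hydroxy-6,7-dimethyl-3-methylideneundec-9-enoate (C2 epimers) | C=C(CC[C@@H](C)[C@](C)(C[C@@H](O[Si](C)(C)C(C)(C)C)c1ccoc1)C/C=C\CO)C(P(=O)(OC)OC)C(=O)OC | intermediate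
30 | methyl (6R,7S,9Z)-7-[(2R)-2-(tert-butyldimethylsilyloxy)-2-(furan-3-yl)ethyl]-2-(dimethoxyphosphoryl)-6,7-dimethyl-3-methylidene-11-oxoundec-9-enoate (C2 epimers) | C=C(CC[C@@H](C)[C@](C)(C[C@@H](O[Si](C)(C)C(C)(C)C)c1ccoc1)C/C=C\C=O)C(P(=O)(OC)OC)C(=O)OC | intermediate
31 | methyl (1E,3Z,6S,7R)-6-[(2R)-2-(tert-butyldimethylsilyloxy)-2-(furan-3-yl)ethyl]-6,7-dimethyl-10-methylidenecyclodeca-1,3-diene-1-carboxylate | C=C1CC[C@@H](C)[C@](C)(C[C@@H](O[Si](C)(C)C(C)(C)C)c2ccoc2)C/C=C\C=C/1C(=O)OC | intermediate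
32 | methyl (1E,3Z,6S,7R)-6-[(2R)-2-(furan-3-yl)-2-hydroxyethyl]-6,7-dimethyl-10-methylidenecyclodeca-1,3-diene-1-carboxylate | C=C1CC[C@@H](C)[C@](C)(C[C@@H](O)c2ccoc2)C/C=C\C=C/1C(=O)OC | intermediate
33 | (2R)-2-methylbutanoic acid | CC[C@@H](C)C(=O)O | starting material
34 | methyl (1E,3Z,6S,7R)-6-{(2R)-2-(furan-3-yl)-2-[(2R)-2-methylbutanoyloxy]ethyl}-6,7-dimethyl-10-methylidenecyclodeca-1,3-diene-1-carboxylate | C=C1CC[C@@H](C)[C@](C)(C[C@@H](OC(=O)[C@H](C)CC)c2ccoc2)C/C=C\C=C/1C(=O)OC | target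

Total steps: 22. Longest linear sequence: 20 steps (1 to 34 through steps 1–4, 6–14 and 16–22); steps 5 and 15 are side branches.

Steps most likely to fail

1. Step 20. Intermolecular olefination (oligomers) may outrun the strained ten-membered closure. During a slow closure the Z enal may isomerise, or the anion may be reprotonated at its methylene terminus so that the double bond moves into conjugation. The fallback forms C9–C10 first as a single bond by intramolecular alkylation and makes the alkene afterwards. It sets out from alkylzinc iodide 25 and rejoins at 31. Negishi coupling of 25 with (2-bromoprop-2-en-1-yl) phenyl sulfone (Pd(OAc)2, SPhos) should give the allyl sulfone F1. LiN(i-Pr)2 and ClCO2Me should convert it into the α-sulfonyl ester F2. Methanolysis (pyridinium p-toluenesulfonate, MeOH) should give the allylic alcohol F3, and CBr4/PPh3 the (Z)-allylic bromide F4. Cs2CO3 in DMF at high dilution should close the ring by SN2 alkylation of the stabilised anion at the primary allylic carbon, giving the macrocyclic sulfonyl ester F5. DBU in warm toluene should then eliminate benzenesulfinic acid toward C9, the only neighbour of C10 that bears hydrogen, to give 31.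

2. Step 17. Acylation, or the final protonation, may take place at the methylene terminus of the allyl anion. This would give the conjugated alkylidene isomer, in which a later deprotonation can also occur at C2. The fallback builds the ester first and introduces phosphorus second. It sets out from 25 and rejoins at 28. Negishi coupling of 25 with methyl 3-bromobut-3-enoate should give the β,γ-unsaturated ester F6. Its lithium dienolate (LiN(i-Pr)2, −78 °C) should be C-phosphinylated at the α-carbon by (MeO)2PCl to the phosphonite F7, which t-BuOOH should oxidise to 28.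

3. Step 4. Substitution at the neopentyl carbon may be too slow, so that ionisation with a 1,2-shift or loss of the silyl enol ether intervenes. The fallback extends the chain by one carbon at the aldehyde stage without any substitution at C11. It sets out from 4 and rejoins at 12. Wittig methylenation (Ph3P=CH2) should give the vinyl compound F8. Hydroboration with 9-BBN and oxidation with NaBO3 should give the primary alcohol F9. Dess–Martin oxidation should give the aldehyde F10. 3-Furyllithium (from 3-bromofuran and n-BuLi at −78 °C) should give the carbinol F11 as a mixture of epimers, and a second Dess–Martin oxidation should give ketone 12.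

Further compounds
F1 | step 20 | (5R,6S,8Z)-6-[(2R)-2-(tert-butyldimethylsilyloxy)-2-(furan-3-yl)ethyl]-5,6-dimethyl-2-methylidene-10-(triethylsilyloxy)dec-8-en-1-yl phenyl sulfone | C=C(CC[C@@H](C)[C@](C)(C[C@@H](O[Si](C)(C)C(C)(C)C)c1ccoc1)C/C=C\CO[Si](CC)(CC)CC)CS(=O)(=O)c1ccccc1
F2 | step 20 | methyl (6R,7S,9Z)-7-[(2R)-2-(tert-butyldimethylsilyloxy)-2-(furan-3-yl)ethyl]-6,7-dimethyl-3-methylidene-2-(phenylsulfonyl)-11-(triethylsilyloxy)undec-9-enoate (C2 epimers) | C=C(CC[C@@H](C)[C@](C)(C[C@@H](O[Si](C)(C)C(C)(C)C)c1ccoc1)C/C=C\CO[Si](CC)(CC)CC)C(C(=O)OC)S(=O)(=O)c1ccccc1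
F3 | step 20 | methyl (6R,7S,9Z)-7-[(2R)-2-(tert-butyldimethylsilyloxy)-2-(furan-3-yl)ethyl]-11-hydroxy-6,7-dimethyl-3-methylidene-2-(phenylsulfonyl)undec-9-enoate (C2 epimers) | C=C(CC[C@@H](C)[C@](C)(C[C@@H](O[Si](C)(C)C(C)(C)C)c1ccoc1)C/C=C\CO)C(C(=O)OC)S(=O)(=O)c1ccccc1
F4 | step 20 | methyl (6R,7S,9Z)-11-bromo-7-[(2R)-2-(tert-butyldimethylsilyloxy)-2-(furan-3-yl)ethyl]-6,7-dimethyl-3-methylidene-2-(phenylsulfonyl)undec-9-enoate (C2 epimers) | C=C(CC[C@@H](C)[C@](C)(C[C@@H](O[Si](C)(C)C(C)(C)C)c1ccoc1)C/C=C\CBr)C(C(=O)OC)S(=O)(=O)c1ccccc1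
F5 | step 20 | methyl (3Z,6S,7R)-6-[(2R)-2-(tert-butyldimethylsilyloxy)-2-(furan-3-yl)ethyl]-6,7-dimethyl-10-methylidene-1-(phenylsulfonyl)cyclodec-3-ene-1-carboxylate (C1 epimers) | C=C1CC[C@@H](C)[C@](C)(C[C@@H](O[Si](C)(C)C(C)(C)C)c2ccoc2)C/C=C\CC1(C(=O)OC)S(=O)(=O)c1ccccc1
F6 | step 17 | methyl (6R,7S,9Z)-7-[(2R)-2-(tert-butyldimethylsilyloxy)-2-(furan-3-yl)ethyl]-6,7-dimethyl-3-methylidene-11-(triethylsilyloxy)undec-9-enoate | C=C(CC[C@@H](C)[C@](C)(C[C@@H](O[Si](C)(C)C(C)(C)C)c1ccoc1)C/C=C\CO[Si](CC)(CC)CC)CC(=O)OC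
F7 | step 17 | methyl (6R,7S,9Z)-7-[(2R)-2-(tert-butyldimethylsilyloxy)-2-(furan-3-yl)ethyl]-2-(dimethoxyphosphanyl)-6,7-dimethyl-3-methylidene-11-(triethylsilyloxy)undec-9-enoate (C2 epimers) | C=C(CC[C@@H](C)[C@](C)(C[C@@H](O[Si](C)(C)C(C)(C)C)c1ccoc1)C/C=C\CO[Si](CC)(CC)CC)C(P(OC)OC)C(=O)OC
F8 | step 4 | [(4-ethenyl-4,5-dimethylcyclohex-1-en-1-yl)oxy]tri(propan-2-yl)silane, ring configuration as in 4 | C1[C@@H](C)[C@](C)(C=C)CC=C1O[Si](C(C)C)(C(C)C)C(C)C
F9 | step 4 | 2-{(1S,6R)-1,6-dimethyl-4-[tri(propan-2-yl)silyloxy]cyclohex-3-en-1-yl}ethan-1-ol | C1[C@@H](C)[C@](C)(CCO)CC=C1O[Si](C(C)C)(C(C)C)C(C)C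
F10 | step 4 | 2-{(1S,6R)-1,6-dimethyl-4-[tri(propan-2-yl)silyloxy]cyclohex-3-en-1-yl}acetaldehyde | C1[C@@H](C)[C@](C)(CC=O)CC=C1O[Si](C(C)C)(C(C)C)C(C)C
F11 | step 4 | 2-{(1S,6R)-1,6-dimethyl-4-[tri(propan-2-yl)silyloxy]cyclohex-3-en-1-yl}-1-(furan-3-yl)ethan-1-ol (both carbinol epimers) | C1[C@@H](C)[C@](C)(CC(O)c2ccoc2)CC=C1O[Si](C(C)C)(C(C)C)C(C)C
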